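## Structural features

Cassyformin is an 8–5′ (phenylcoumaran) neolignan: a 2,3-dihydro-1-benzofuran in which benzene ring A is fused to dihydrofuran ring B, with a second benzene ring C (3,4-dihydroxy-5-methoxyphenyl) attached at C2. Ring A carries a methoxy group at C7 (ortho to the ring oxygen O1) and an (E)-propenal chain at C5 (para to O1); C3 carries a hydroxymethyl group. C2 (R) and C3 (S) are adjacent stereocentres, with the aryl and hydroxymethyl groups trans. The fragile groups are the free catechol of ring C (oxidation, metal chelation), the enal (hydride, hydrogenation, nucleophiles) and the benzylic ether bond O1–C2. That bond lies para to a phenolic oxygen of ring C, so it is open to hydrogenolysis, Lewis acids and quinone-methide formation. The real difficulty is the C3–C3a bond together with the trans C2/C3 pair in one absolute configuration, reached by chemistry whose end-game needs neither hydrogenolysis nor a strong Lewis acid. The feature the key step exploits is that C3 bears both the ring-A carbon C3a and a one-carbon oxygenated substituent. Ring A, C2, C3, the hydroxymethyl carbon and ring C are therefore a constitutional isomer of the flavanone skeleton: moving C3a from C3 to the hydroxymethyl carbon turns ring B into a chroman-4-one.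

## Logic of the disconnections

In one sentence: the trans-dihydrobenzofuran is made by an oxidative ring contraction, mediated by trivalent iodine, of the enantioenriched 2-arylchroman-4-one 10, in which the ring-A carbon shifts from the carbonyl carbon to C3.

17 from 15 (through 16). No skeletal bond is cut; the two aryl ester C–O bonds, the acetal C–O bonds and the ester oxidation level are adjusted. The reason is that the free catechol, the enal and the hydroxymethyl group are the three fragile functions, and releasing them together in the last operation means no earlier step has to tolerate them. The gain is that 15 carries every sensitive group in a robust masked form. The demand is a hydride that reduces the alkyl ester and cleaves the aryl esters without touching the acetal or the styrenyl alkene, followed by acid mild enough for the O1–C2 bond.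

15 from 13 and 14. The bond cut is C5–C(α) of the side chain (aryl–alkenyl). The three-carbon chain arrives with its E geometry and aldehyde oxidation level already in place, and the bromine that it replaces is inert in all earlier steps. The gain is the removal of the whole side chain. The demand is a coupling mild enough to spare the enolisable C3–H next to the ester and the aryl esters.

13 from 10 (key). The bond C3–C3a is cut and C3a is joined instead to the ester carbon (a retro 1,2-aryl shift), which expands ring B to a chroman-4-one. The reason is that the hard C3–C3a bond and the trans stereo pair are traded for a ketone with an achiral CH2 group and a single stereocentre at C2. The bond to ring A already exists in 10 as the aryl–carbonyl bond, and the carbonyl carbon is exactly the one-carbon substituent needed at C3. The gain is two stereocentres reduced to one and a neolignan core reduced to a flavanone. The demand is that the ring-A carbon migrates rather than ring C, that the electrophile adds anti to the C2 aryl group, and that C2 does not racemise in acid.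

10 from 9 and 5. The bond cut is C2–C1′ (C2 to ring C). An enantioselective conjugate arylation sets C2 from a flat, achiral chromone. The gain is two achiral fragments of similar size. The demand is catalyst control of the enone face and a catalytic cycle that leaves the C–Br bond and the aryl esters alone.

9 from 7 and 7 from 6. The bonds cut are O1–C2 and C2–C3 (C2 comes from a formamide acetal through 8), then C–Br. The gain is a commercial acetophenone. The demand is bromination only para to the phenol.

5 from 4, 4 from 3, 3 from 1 (through 2). The bonds cut are C–B, two acyl C–O bonds, and the aryl C–O bond that replaces the formyl group of 1. The gain is a commercial aldehyde in which bromine and the oxygen pattern are already correctly placed. The demand is a borylation compatible with aryl esters that delivers the free boronic acid.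

## Other disconnections considered

Alternative 1: the first idea, the biogenetic 8–5′ coupling. The cut is C3–C3a and O1–C2 together; the forward step is an oxidative radical cross-coupling (Ag2O or a laccase/peroxidase) of a guaiacyl-type and a 5-hydroxyguaiacyl-type para-hydroxycinnamate to give the racemic phenylcoumaran A1. It is short, but nothing in the substrates controls absolute configuration. Cross-coupling competes statistically with the two homo-couplings, and the catechol partner is expected to oxidise to an ortho-quinone instead of coupling as a phenoxyl radical. A resolution and oxidation-level corrections would follow. The chosen plan sets C2 by catalyst and C3 by substrate control.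

Alternative 2: the cut is C2–C3; the forward step is an intramolecular C–H insertion of the dirhodium carbenoid from diazo ester A2 into the benzylic ether C–H, with a chiral dirhodium tetracarboxylate such as Rh2(DOSP)4 (enantiomer chosen for the R configuration at C2), giving the cis ester A3, which must then be epimerised to trans. Both stereocentres would rest on catalyst control in a step that is sensitive to the substituents flanking the ether oxygen (here a methoxy group on one side and the carbenoid carbon on the other). The kinetic product is cis, and its base epimerisation passes through an ester enolate that can expel the phenoxide O1. The diazo ester also needs a longer fragment synthesis. The chosen plan gives the trans isomer directly from a precursor made in one catalytic step.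

Alternative 3: no skeletal cut; both stereocentres are taken back to the aromatic benzofuran A4, and the forward step is an enantioselective hydrogenation of the furan C2=C3 bond with a chiral homogeneous hydrogenation catalyst to give A3, again followed by epimerisation. The C2=C3 bond of A4 is tetrasubstituted, part of an aromatic ring and conjugated to the ester, which is the least favourable case for such hydrogenations. The conditions would also threaten the C–Br bond and the benzyl ethers, and the cis product would still need correcting. The ring contraction avoids reduction altogether.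

Key step: step 7

Assumption: the (S)-configured pyridine–oxazoline ligand in step 6 is taken to give the (2R)-chromanone by the facial sense it shows with cyclic enones; if the sense is opposite, the (R) ligand is used and nothing else changes.

## Steps

Step 1
Reactants: 1 5-bromo-2-hydroxy-3-methoxybenzaldehyde
Product: 3 5-bromo-3-methoxybenzene-1,2-diol, via aryl formate 2 (not isolated)
Conditions: 30% aq H2O2, 1 M aq NaOH, 0 °C to rt, N2; then 2 M HCl
Reagents that add atoms: hydrogen peroxide OO
Why: Dakin oxidation: hydroperoxide adds to the ortho-hydroxy aldehyde, the aryl group migrates to oxygen and the formate 2 is saponified in the same medium; ortho-hydroxybenzaldehydes are the classical substrates and no stereocentre is involved.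

Step 2
Reactants: 3 5-bromo-3-methoxybenzene-1,2-diol
Product: 4 5-bromo-3-methoxy-1,2-phenylene bis(2,2-dimethylpropanoate)
Conditions: pivaloyl chloride (2.5 equiv), Et3N, DMAP (cat.), CH2Cl2, 0 °C to rt
Reagents that add atoms: pivaloyl chloride CC(C)(C)C(=O)Cl
Why: DMAP-catalysed O-acylation of both phenols; pivalates are chosen because they resist the acid and oxidant of step 7, make ring C electron-poor there, and are removed by the hydride of step 9.

Step 3
Reactants: 4 5-bromo-3-methoxy-1,2-phenylene bis(2,2-dimethylpropanoate)
Product: 5 [3-methoxy-4,5-bis(pivaloyloxy)phenyl]boronic acid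
Conditions: B2(OH)4, chloro(2-dicyclohexylphosphino-2',4',6'-triisopropyl-1,1'-biphenyl)[2-(2'-amino-1,1'-biphenyl)]palladium (second-generation XPhos precatalyst, 2 mol%), XPhos (4 mol%), KOAc, EtOH, 80 °C; aqueous work-up
Reagents that add atoms: tetrahydroxydiboron OB(O)B(O)O
Why: Miyaura-type palladium-catalysed borylation of an aryl bromide with tetrahydroxydiboron gives the free boronic acid directly; the weak base KOAc and the hindered aryl esters are compatible.

Step 4
Reactants: 6 1-(2-hydroxy-3-methoxyphenyl)ethan-1-one
Product: 7 1-(5-bromo-2-hydroxy-3-methoxyphenyl)ethan-1-one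
Conditions: N-bromosuccinimide, MeCN, 0 °C to rt
Reagents that add atoms: N-bromosuccinimide O=C1CCC(=O)N1Br
Why: Electrophilic aromatic bromination; the position para to the phenol (and meta to the acetyl group) is the only strongly activated free site, so the 5-bromo isomer should form.

Step 5
Reactants: 7 1-(5-bromo-2-hydroxy-3-methoxyphenyl)ethan-1-one
Product: 9 6-bromo-8-methoxy-4H-chromen-4-one, via enaminone 8 (not isolated)
Conditions: Me2NCH(OMe)2, toluene, 100 °C; then conc. HCl, CH2Cl2, 40 °C
Reagents that add atoms: N,N-dimethylformamide dimethyl acetal COC(OC)N(C)C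
Why: Condensation of the methyl ketone with the formamide acetal gives enaminone 8; under acid the phenol adds to the β-carbon and dimethylamine is lost (addition–elimination), the standard enaminone route to 2,3-unsubstituted chromones.

Step 6
Reactants: 9 6-bromo-8-methoxy-4H-chromen-4-one; 5 [3-methoxy-4,5-bis(pivaloyloxy)phenyl]boronic acid (2 equiv)
Product: 10 (2R)-6-bromo-8-methoxy-2-[3-methoxy-4,5-bis(pivaloyloxy)phenyl]-2,3-dihydro-4H-chromen-4-one
Conditions: Pd(OCOCF3)2 (5 mol%), (S)-4-tert-butyl-2-(pyridin-2-yl)-4,5-dihydro-1,3-oxazole (6 mol%), NH4PF6 (30 mol%), H2O (5 equiv), ClCH2CH2Cl, 60 °C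
Reagents that add atoms: none
Why: Palladium-catalysed asymmetric conjugate addition of an arylboronic acid to a chromone: transmetalation to divalent palladium, enantio-determining insertion of C2=C3 into the aryl–palladium bond under control of the chiral pyridine–oxazoline ligand (sets C2 as R), and protonolysis of the palladium enolate by water. The cycle stays at divalent palladium, so the C–Br bond is not engaged, and the absence of base spares the aryl esters and the base-labile flavanone.

Step 7
Reactants: 10 (2R)-6-bromo-8-methoxy-2-[3-methoxy-4,5-bis(pivaloyloxy)phenyl]-2,3-dihydro-4H-chromen-4-one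
Product: 13 methyl (2R,3R)-5-bromo-7-methoxy-2-[3-methoxy-4,5-bis(pivaloyloxy)phenyl]-2,3-dihydro-1-benzofuran-3-carboxylate, via methyl enol ether 11 (not isolated), via C3 iodane ketal 12 (not isolated)
Conditions: PhI(OAc)2 (1.3 equiv), conc. H2SO4 (2 equiv), HC(OMe)3, 0 °C to rt; aq NaHCO3 work-up
Reagents that add atoms: trimethyl orthoformate COC(OC)OC (the OCH3 of the ester); water O (the carbonyl oxygen of the ester, on hydrolysis of the dimethoxycarbenium ion)
Why: Acid and trimethyl orthoformate convert ketone 10 into methyl enol ether 11, which the electrophilic trivalent iodine reagent attacks at C3 on the face anti to the C2 aryl group, methanol capturing the oxocarbenium ion to give the 2,3-trans iodane ketal 12. In the diequatorial half-chair of 12 the C3–I bond is antiperiplanar to the ring bond C4–C4a; the phenyl-λ3-iodanyl group is a hypernucleofuge, and as it leaves, C4a shifts from C4 to C3 with inversion at C3, pushed by the two methoxy groups on C4, which end as a dialkoxycarbenium ion and, after hydrolysis, as the methyl ester. The closest known reaction type is the oxidative ring contraction of flavanones to trans-2-aryl-2,3-dihydrobenzofuran-3-carboxylates by trivalent iodine or Tl(NO3)3 in trimethyl orthoformate, a 1,2-aryl shift of an α-iodanyl ketal. No ring is closed by cyclisation: ring B arises by contraction of the pyranone (bond C3–C4a made, bond C4–C4a broken), so that C4 leaves the ring and becomes the exocyclic ester carbon, the future hydroxymethyl carbon. The new stereocentre C3 is set by the existing centre C2 (substrate control): anti iodination followed by invertive migration places the ester trans to the aryl group, (2R,3R), which is also the more stable isomer. The selectivity needed is migration of C4a in preference to migration of the C2 aryl group (isoflavone path), migration of O1 (aurone path) or loss of H2 (flavone path); it is secured by the conformation of 12 (aryl shift and anti elimination need the disfavoured diaxial or cis arrangement), by the push of the two methoxy groups at C4 and the donor O1 ortho to C4a, and by the two pivaloyloxy groups, which make ring C a poor migrating group, a poor stabiliser of positive charge at C2 and inert to the oxidant. C2 is not touched, and the electron-poor ring C disfavours acid-induced opening of the O1–C2 bond, so the configuration set in step 6 should be carried over.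

Step 8
Reactants: 13 methyl (2R,3R)-5-bromo-7-methoxy-2-[3-methoxy-4,5-bis(pivaloyloxy)phenyl]-2,3-dihydro-1-benzofuran-3-carboxylate; 14 2-[(1E)-3,3-diethoxyprop-1-en-1-yl]-4,4,5,5-tetramethyl-1,3,2-dioxaborolane
Product: 15 methyl (2R,3R)-5-[(1E)-3,3-diethoxyprop-1-en-1-yl]-7-methoxy-2-[3-methoxy-4,5-bis(pivaloyloxy)phenyl]-2,3-dihydro-1-benzofuran-3-carboxylate
Conditions: Pd(OAc)2 (5 mol%), SPhos (10 mol%), K3PO4 (2 equiv), THF–H2O (10:1), 40 °C; work-up without acid, chromatography on Et3N-treated silica
Reagents that add atoms: none
Why: Suzuki–Miyaura coupling of the aryl bromide with an (E)-alkenyl pinacol boronate proceeds with retention of alkene geometry; the active biarylphosphine catalyst allows a low temperature and a mild base, which should spare the enolisable C3–H, the aryl esters and the acetal that masks the enal.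

Step 9
Reactants: 15 methyl (2R,3R)-5-[(1E)-3,3-diethoxyprop-1-en-1-yl]-7-methoxy-2-[3-methoxy-4,5-bis(pivaloyloxy)phenyl]-2,3-dihydro-1-benzofuran-3-carboxylate
Product: 17 cassyformin [(2E)-3-[(2R,3S)-2-(3,4-dihydroxy-5-methoxyphenyl)-3-(hydroxymethyl)-7-methoxy-2,3-dihydro-1-benzofuran-5-yl]prop-2-enal], via triol diethyl acetal 16 (not isolated)
Conditions: LiAlH4 (4 equiv), THF, 0 °C; EtOAc quench; then 1 M aq HCl, THF, rt
Reagents that add atoms: water O (the aldehyde oxygen, on acetal hydrolysis)
Why: Hydride reduction with LiAlH4 takes the methyl ester to the primary alcohol and cleaves both aryl pivalates, while the acetal and the unactivated styrenyl alkene are inert to hydride; the acidic work-up then hydrolyses acetal 16 to the (E)-enal. No stereocentre is touched, and the change of descriptor at C3 from R to S reflects only the change in substituent priority.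

## Compound list

1 | 5-bromo-2-hydroxy-3-methoxybenzaldehyde | COc1cc(Br)cc(C=O)c1O | starting material
2 | 5-bromo-2-hydroxy-3-methoxyphenyl formate | COc1cc(Br)cc(OC=O)c1O | intermediate (not isolated)
3 | 5-bromo-3-methoxybenzene-1,2-diol | COc1cc(Br)cc(O)c1O | intermediate
4 | 5-bromo-3-methoxy-1,2-phenylene bis(2,2-dimethylpropanoate) | COc1cc(Br)cc(OC(=O)C(C)(C)C)c1OC(=O)C(C)(C)C | intermediate
5 | [3-methoxy-4,5-bis(pivaloyloxy)phenyl]boronic acid | COc1cc(B(O)O)cc(OC(=O)C(C)(C)C)c1OC(=O)C(C)(C)C | intermediate
6 | 1-(2-hydroxy-3-methoxyphenyl)ethan-1-one | CC(=O)c1cccc(OC)c1O | starting material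
7 | 1-(5-bromo-2-hydroxy-3-methoxyphenyl)ethan-1-one | CC(=O)c1cc(Br)cc(OC)c1O | intermediate
8 | (2E)-1-(5-bromo-2-hydroxy-3-methoxyphenyl)-3-(dimethylamino)prop-2-en-1-one | CN(C)/C=C/C(=O)c1cc(Br)cc(OC)c1O | intermediate (not isolated)
9 | 6-bromo-8-methoxy-4H-chromen-4-one | COc1cc(Br)cc2c(=O)ccoc12 | intermediate
10 | (2R)-6-bromo-8-methoxy-2-[3-methoxy-4,5-bis(pivaloyloxy)phenyl]-2,3-dihydro-4H-chromen-4-one | COc1cc([C@H]2CC(=O)c3cc(Br)cc(OC)c3O2)cc(OC(=O)C(C)(C)C)c1OC(=O)C(C)(C)C | intermediate
11 | (2R)-6-bromo-4,8-dimethoxy-2-[3-methoxy-4,5-bis(pivaloyloxy)phenyl]-2H-chromene | COc1cc([C@H]2C=C(OC)c3cc(Br)cc(OC)c3O2)cc(OC(=O)C(C)(C)C)c1OC(=O)C(C)(C)C | intermediate (not isolated)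
12 | (2S,3S)-3-[acetoxy(phenyl)-λ3-iodanyl]-6-bromo-4,4,8-trimethoxy-2-[3-methoxy-4,5-bis(pivaloyloxy)phenyl]chromane (2,3-trans) | COc1cc([C@@H]2Oc3c(OC)cc(Br)cc3C(OC)(OC)[C@H]2I(OC(C)=O)c4ccccc4)cc(OC(=O)C(C)(C)C)c1OC(=O)C(C)(C)C | intermediate (not isolated)
13 | methyl (2R,3R)-5-bromo-7-methoxy-2-[3-methoxy-4,5-bis(pivaloyloxy)phenyl]-2,3-dihydro-1-benzofuran-3-carboxylate | COc1cc([C@@H]2Oc3c(OC)cc(Br)cc3[C@H]2C(=O)OC)cc(OC(=O)C(C)(C)C)c1OC(=O)C(C)(C)C | intermediate
14 | 2-[(1E)-3,3-diethoxyprop-1-en-1-yl]-4,4,5,5-tetramethyl-1,3,2-dioxaborolane | CCOC(OCC)/C=C/B1OC(C)(C)C(C)(C)O1 | starting material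
15 | methyl (2R,3R)-5-[(1E)-3,3-diethoxyprop-1-en-1-yl]-7-methoxy-2-[3-methoxy-4,5-bis(pivaloyloxy)phenyl]-2,3-dihydro-1-benzofuran-3-carboxylate | COc1cc([C@@H]2Oc3c(OC)cc(/C=C/C(OCC)OCC)cc3[C@H]2C(=O)OC)cc(OC(=O)C(C)(C)C)c1OC(=O)C(C)(C)C | intermediate
16 | 5-[(2R,3S)-5-[(1E)-3,3-diethoxyprop-1-en-1-yl]-3-(hydroxymethyl)-7-methoxy-2,3-dihydro-1-benzofuran-2-yl]-3-methoxybenzene-1,2-diol | COc1cc([C@@H]2Oc3c(OC)cc(/C=C/C(OCC)OCC)cc3[C@H]2CO)cc(O)c1O | intermediate (not isolated)
17 | cassyformin, (2E)-3-[(2R,3S)-2-(3,4-dihydroxy-5-methoxyphenyl)-3-(hydroxymethyl)-7-methoxy-2,3-dihydro-1-benzofuran-5-yl]prop-2-enal | COc1cc([C@@H]2Oc3c(OC)cc(/C=C/C=O)cc3[C@H]2CO)cc(O)c1O | target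

## Step count and risks

Total step count: 9. Longest linear sequence: 7 steps (steps 1, 2, 3, 6, 7, 8, 9).

Step 7 (key step). What may go wrong: migration of the C2 aryl group or of O1 in place of the ring-A carbon, dehydrogenation to the flavone, solvolytic displacement of the iodane by methanol, or partial loss of configuration at C2 through acid-induced opening of the pyranone. Fallback (a carbene route to the same 1,2-shift, setting out from 10 and returning at 13): 10 is acylated at C3 with LiN(SiMe3)2 and CF3CO2CH2CF3 at −78 °C to give the (2R)-3-(trifluoroacetyl)chromanone F1. Detrifluoroacetylative diazo transfer with CH3SO2N3 and Et3N gives the (2S)-3-diazochromanone F2 (same spatial arrangement at C2). Irradiation of F2 in methanol (Wolff rearrangement) expels nitrogen, the ring-A carbon shifts to the carbene carbon C3, and methanol traps the ring-contracted ketene. This should give 13 together with its cis C3 epimer F3, which is equilibrated to 13 with DBU.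

Step 6. What may go wrong: slow transmetalation and protodeboronation of the electron-poor boronic acid, insufficient enantioselectivity, or the opposite facial sense. Fallback (resolution in place of asymmetric catalysis, setting out from 9 and returning at 10): the same addition of 5 to 9 is run with Pd(OCOCF3)2 and achiral 2,2'-bipyridine to give the racemic chromanone F4. Kinetic resolution by asymmetric transfer hydrogenation with RuCl[(S,S)-TsDPEN](p-cymene) in HCO2H–Et3N (or its enantiomer, whichever consumes the (2S)-ketone faster) converts the unwanted enantiomer into the cis (2S,4S)-chroman-4-ol F5 and leaves 10, separated by chromatography.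

Step 8. What may go wrong: base-mediated enolisation at C3 with expulsion and re-addition of the phenoxide O1 (loss of configuration at C2), hydrolysis of the aryl esters, or acetal loss on purification. Fallback (reduction before coupling, setting out from 13 and returning at 16): LiAlH4 reduces 13 to the bromo triol F6, which no longer has an enolisable centre. TBSCl and imidazole give the tris(silyl ether) F7. Suzuki–Miyaura coupling of F7 with 14 under the conditions of step 8 gives the silylated acetal F8. HF·pyridine in THF removes the three silyl groups to give 16, which the aqueous acidic work-up takes on to 17.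

Step 3. What may go wrong: transesterification of the aryl pivalates in hot ethanol, protodeboronation, or difficult isolation of the free boronic acid (boroxine formation). Fallback (an isolable boronic ester and a separate unmasking, setting out from 4 and returning at 5): Miyaura borylation of 4 with B2pin2, PdCl2(dppf) and KOAc in dioxane at 80 °C gives the pinacol boronate F9, which is purified by chromatography and cleaved with NaIO4 and NH4OAc in acetone–water to 5.

## Further compounds

F1 | step 7 | (2R)-6-bromo-8-methoxy-2-[3-methoxy-4,5-bis(pivaloyloxy)phenyl]-3-(trifluoroacetyl)-2,3-dihydro-4H-chromen-4-one (C3 enolisable, unassigned) | COc1cc([C@H]2C(C(=O)C(F)(F)F)C(=O)c3cc(Br)cc(OC)c3O2)cc(OC(=O)C(C)(C)C)c1OC(=O)C(C)(C)C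
F2 | step 7 | (2S)-6-bromo-3-diazo-8-methoxy-2-[3-methoxy-4,5-bis(pivaloyloxy)phenyl]-2,3-dihydro-4H-chromen-4-one | COc1cc([C@H]2C(=[N+]=[N-])C(=O)c3cc(Br)cc(OC)c3O2)cc(OC(=O)C(C)(C)C)c1OC(=O)C(C)(C)C
F3 | step 7 | methyl (2R,3S)-5-bromo-7-methoxy-2-[3-methoxy-4,5-bis(pivaloyloxy)phenyl]-2,3-dihydro-1-benzofuran-3-carboxylate (cis) | COc1cc([C@@H]2Oc3c(OC)cc(Br)cc3[C@@H]2C(=O)OC)cc(OC(=O)C(C)(C)C)c1OC(=O)C(C)(C)C
F4 | step 6 | racemic 6-bromo-8-methoxy-2-[3-methoxy-4,5-bis(pivaloyloxy)phenyl]-2,3-dihydro-4H-chromen-4-one | COc1cc(C2CC(=O)c3cc(Br)cc(OC)c3O2)cc(OC(=O)C(C)(C)C)c1OC(=O)C(C)(C)C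
F5 | step 6 | (2S,4S)-6-bromo-8-methoxy-2-[3-methoxy-4,5-bis(pivaloyloxy)phenyl]-3,4-dihydro-2H-chromen-4-ol (cis) | COc1cc([C@@H]2C[C@H](O)c3cc(Br)cc(OC)c3O2)cc(OC(=O)C(C)(C)C)c1OC(=O)C(C)(C)C
F6 | step 8 | 5-[(2R,3S)-5-bromo-3-(hydroxymethyl)-7-methoxy-2,3-dihydro-1-benzofuran-2-yl]-3-methoxybenzene-1,2-diol | COc1cc([C@@H]2Oc3c(OC)cc(Br)cc3[C@H]2CO)cc(O)c1O
F7 | step 8 | (2R,3S)-5-bromo-2-[3,4-bis(tert-butyldimethylsilyloxy)-5-methoxyphenyl]-3-[(tert-butyldimethylsilyloxy)methyl]-7-methoxy-2,3-dihydro-1-benzofuran | COc1cc([C@@H]2Oc3c(OC)cc(Br)cc3[C@H]2CO[Si](C)(C)C(C)(C)C)cc(O[Si](C)(C)C(C)(C)C)c1O[Si](C)(C)C(C)(C)C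
F8 | step 8 | (2R,3S)-2-[3,4-bis(tert-butyldimethylsilyloxy)-5-methoxyphenyl]-3-[(tert-butyldimethylsilyloxy)methyl]-5-[(1E)-3,3-diethoxyprop-1-en-1-yl]-7-methoxy-2,3-dihydro-1-benzofuran | COc1cc([C@@H]2Oc3c(OC)cc(/C=C/C(OCC)OCC)cc3[C@H]2CO[Si](C)(C)C(C)(C)C)cc(O[Si](C)(C)C(C)(C)C)c1O[Si](C)(C)C(C)(C)C
F9 | step 3 | 3-methoxy-5-(4,4,5,5-tetramethyl-1,3,2-dioxaborolan-2-yl)-1,2-phenylene bis(2,2-dimethylpropanoate) | COc1cc(B2OC(C)(C)C(C)(C)O2)cc(OC(=O)C(C)(C)C)c1OC(=O)C(C)(C)C
A1 | alternative 1 | racemic methyl (2E)-3-[(2RS,3RS)-2-(3,4-dihydroxy-5-methoxyphenyl)-7-methoxy-3-(methoxycarbonyl)-2,3-dihydro-1-benzofuran-5-yl]prop-2-enoate (one enantiomer drawn) | COc1cc([C@@H]2Oc3c(OC)cc(/C=C/C(=O)OC)cc3[C@H]2C(=O)OC)cc(O)c1O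
A2 | alternative 2 | methyl 2-[2-{[3,4-bis(benzyloxy)-5-methoxyphenyl]methoxy}-5-bromo-3-methoxyphenyl]-2-diazoacetate | COC(=O)C(=[N+]=[N-])c1cc(Br)cc(OC)c1OCc1cc(OC)c(OCc2ccccc2)c(OCc2ccccc2)c1
A3 | alternative 2 | methyl (2R,3S)-2-[3,4-bis(benzyloxy)-5-methoxyphenyl]-5-bromo-7-methoxy-2,3-dihydro-1-benzofuran-3-carboxylate (cis) | COc1cc([C@@H]2Oc3c(OC)cc(Br)cc3[C@@H]2C(=O)OC)cc(OCc2ccccc2)c1OCc1ccccc1
A4 | alternative 3 | methyl 2-[3,4-bis(benzyloxy)-5-methoxyphenyl]-5-bromo-7-methoxy-1-benzofuran-3-carboxylate | COC(=O)c1c(-c2cc(OC)c(OCc3ccccc3)c(OCc3ccccc3)c2)oc2c(OC)cc(Br)cc12
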